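Keep the starting material, free catalyst and second catalyst as in the blue and ochre runs, set the reagent at 18.0 mM, and decide from those two runs whether the flask needs its whole 40 min and when to sample for 30% of product.

the same everywhere: starting material 20 mM; free catalyst 100 µM
- blue: reagent 12 mM; second catalyst 2 mM; run made earlier
- ochre: reagent 27 mM; second catalyst 2 mM; run made earlier
- flask: reagent 18.0 mM; second catalyst 2.0 mM; time 40 min

| blue: time / min | blue: product / % | ochre: time / min | ochre: product / % |
|---|---|---|---|
| 10.0 | 17.8 | 10.0 | 33.7 |
| 15.0 | 25.4 | 15.0 | 47.1 |
| 20.0 | 30.6 | 20.0 | 56.2 |
| 30.0 | 38.2 | 30.0 | 68.8 |

(scatter of a reading: 0.3 percentage points)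

- time up to 40 min at which product stands highest
- the amount of product, in percent of the starting material charged, at that time
- the first time at which product reaches 30%, in the same percent, in min

We read the blue run through the integrated second-order law between its readings at 10.0 min and 30.0 min, and the slope is 0.00235 /mM/min. We call this the pairing constant k: product made per minute for each mM of charge not yet product times each mM of reagent. The ochre run, with a different reagent charge and read the same way, gives 0.00235 /mM/min, from readings with a scatter of 0.3 percentage points. Both lines start late, by 2.08 min on average.

In the flask the reagent stands below the starting material, so it is the limiting reagent, and product can reach 90.0% of the charge. Our reckoning with k and the delay puts 30% at 12.5 min and gives 59.5% at 40 min. That is short of the cap, and k reckons product still forming at 0.116 mM/min at that time, so we run the whole time and sample near 12.5 min.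

The forecast, from these same runs, gives 40 min, 59.3% and 12.5 min, and calls the delay “a short induction, perhaps a build-up of an intermediate or active catalyst”.

The flask stands highest at 40.0 min with 60.3% of product, and reaches 30% at 12.4 min.

    reagent + catalyst intermediate → second catalyst + product (k = 17.0 /M/s)
    starting material + free catalyst ⇌ free catalyst + open intermediate (K = 2.20, k = 59.0 /M/s)
    second catalyst + open intermediate ⇌ catalyst intermediate (K = 1.90 /M, k = 5.90 /M/s)

At 40.0 min the flask holds 12.8% of the starting material charged as starting material, 26.9% of it as open intermediate, and 0.979% of the second catalyst charged as catalyst intermediate, together 7.94 mM not yet product. With the 5.94 mM of reagent left, k reckons 0.111 mM/min of product still forming there. In the neighbouring flask with 7.2 mM of reagent, k and the delay reckon 27.7% at 40.0 min, and that flask gave 28.5%.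

(The readings are calculated from invented constants; scatter was added.)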